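**Plan**
The target is (2R,3'E,7'E)-α-tocotrienol. Retrosynthesis first puts a temporary carbonyl on the benzylic C4 and an acetate on O6, then cuts the C2–C1' bond between the pyran ring and the side chain.
The enabling feature is that C2 is α to the ring oxygen O1 and β to C4 through C3. With C4 as a carbonyl, C2 becomes the electrophilic 2-position of a 4-silyloxybenzopyrylium, and the saturated C1'–C2' pair next to the 3'-alkene is what 1,2-hydrometalation of a terminal 1,3-diene delivers.
Forward, the pyranone ring is built on trimethylhydroquinone (C-acetylation, Claisen condensation, cyclodehydration), and the tetraene comes from (2E,6E)-farnesol (oxidation, Wittig methylenation).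
The fragments are joined by hydrozirconation and copper-catalysed asymmetric conjugate addition; one mixed-hydride operation then removes the C4 carbonyl and the acetate.
The C2 (R) centre comes from the chiral phosphoramidite–copper catalyst in step 6; both E alkenes come from farnesol and are never touched.

Key step: step 6

Assumption: the sense of induction of the phosphoramidite–copper catalyst on this cation cannot be predicted with confidence; the route is written with the (S,R,R) ligand, and its mirror image is to be used if a test run shows delivery to the Si face of C2.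

**Step 1**
Reactants: 1 trimethylhydroquinone (2,3,5-trimethylbenzene-1,4-diol)
Product: 2 acetyl-trimethylhydroquinone (1-(2,5-dihydroxy-3,4,6-trimethylphenyl)ethan-1-one)
Conditions: AcOH, BF3·OEt2 (Lewis-acid medium), 100 °C; then H2O
Reagents that add atoms: acetic acid, CC(=O)O
Why: Friedel–Crafts C-acylation (through the O-acetate and a Fries-type shift) can only take place at the single unsubstituted ring position, and chelation of the ortho hydroxyl to the new carbonyl should stop further reaction.

**Step 2**
Reactants: 2 acetyl-trimethylhydroquinone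
Product: 4 hydroxychromone (6-hydroxy-2,5,7,8-tetramethyl-4H-chromen-4-one), via β-diketone 3 (not isolated)
Conditions: NaH (5 equiv), EtOAc (6 equiv), THF, 0 °C to reflux, argon; then conc. HCl, AcOH, 90 °C
Reagents that add atoms: ethyl acetate, CCOC(C)=O
Why: Crossed Claisen condensation of the ketone enolate with ethyl acetate should give the β-diketone, driven by its deprotonation, and acid then closes the pyranone ring by attack of the ortho hydroxyl on the distal carbonyl and loss of water (cyclodehydration to a 2-methylchromone).

**Step 3**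
Reactants: 4 hydroxychromone
Product: 5 acetoxychromone (2,5,7,8-tetramethyl-4-oxo-4H-chromen-6-yl acetate)
Conditions: Ac2O, pyridine, DMAP (cat.), CH2Cl2, rt
Reagents that add atoms: acetic anhydride, CC(=O)OC(C)=O
Why: DMAP-catalysed acylation of the only free hydroxyl masks the acidic phenol against the alkylmetal of step 6 with a group that step 7 removes without an extra operation.

**Step 4**
Reactants: 6 (2E,6E)-farnesol
Product: 7 (2E,6E)-farnesal
Conditions: TEMPO (10 mol%), PhI(OAc)2 (1.1 equiv), CH2Cl2, rt
Reagents that add atoms: none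
Why: Oxoammonium (TEMPO) oxidation of an allylic primary alcohol stops at the enal and should not isomerise the adjacent E alkene.

**Step 5**
Reactants: 7 (2E,6E)-farnesal
Product: 8 tetraene ((3E,7E)-4,8,12-trimethyltrideca-1,3,7,11-tetraene)
Conditions: Ph3PCH3Br, KOtBu, THF, 0 °C; then 7, −78 °C to rt
Reagents that add atoms: methylenetriphenylphosphorane, C=P(c1ccccc1)(c1ccccc1)c1ccccc1 (made in the flask from methyltriphenylphosphonium bromide, C[P+](c1ccccc1)(c1ccccc1)c1ccccc1.[Br-])
Why: Wittig methylenation of the enal with the unstabilised ylide gives the terminal 1,3-diene without a new stereo element and leaves the 3E alkene untouched.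

**Step 6**
Reactants: 5 acetoxychromone; 8 tetraene
Product: 12 (R)-4-oxo-α-tocotrienyl acetate, via alkylzirconocene chloride 9 (not isolated), via 4-silyloxybenzopyrylium triflate 10 (not isolated), via silyl enol ether 11 (not isolated)
Conditions: 8 (1.6 equiv), Cp2ZrHCl (1.5 equiv), CH2Cl2, rt; separately 5, TMSOTf (1.2 equiv), CH2Cl2, 0 °C; combine in the presence of (CuOTf)2·C6H6 (5 mol%) and (S,R,R)-O,O'-(1,1'-binaphthyl-2,2'-diyl) N,N-bis(1-phenylethyl)phosphoramidite (12 mol%), Et2O/CH2Cl2, −30 °C to rt, dark; then 1 M HCl, THF, 0 °C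
Reagents that add atoms: none
Why: Proposed new method: syn-1,2-hydrozirconation of the monosubstituted terminus of the diene of 8 should give the primary homoallylic alkylzirconocene 9, which transmetalates to a phosphoramidite-bound alkyl complex of monovalent copper, while TMSOTf O-silylates the vinylogous-ester carbonyl of 5 to the 4-silyloxybenzopyrylium 10; π-complexation at C2=C3, oxidative addition at C2 to a trivalent copper species and reductive elimination then form the C2–C1' bond and leave silyl enol ether 11, which is hydrolysed to 12 on work-up. The closest known reaction types are the copper/phosphoramidite-catalysed asymmetric conjugate addition of alkylzirconocenes made in situ to β-methyl cyclic enones (quaternary centres, chlorosilane-assisted), the addition of carbon nucleophiles to 4-silyloxybenzopyrylium triflates, and the copper-catalysed enantioselective alkynylation of 2-substituted chromones through the same cations; the new element is an sp3 alkyl group delivered to a 2-alkylchromone. No ring is closed, because the pyran ring is already in place. The C2 stereocentre is set by the chiral ligand on copper, which must deliver C1' to the Re face of C2 (O1, C3, CH3 clockwise) to give the R configuration. The step needs 1,4- over 1,2-addition, secured by the OSiMe3 group on C4 and the peri 5-methyl group; it needs chemoselective hydrometalation, secured by the inertness of the three trisubstituted alkenes towards Cp2ZrHCl; and it needs retention of the 3'E geometry, secured because 1,2-addition to the diene never makes that alkene part of an allyl-metal.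

**Step 7**
Reactants: 12 (R)-4-oxo-α-tocotrienyl acetate
Product: 14 (R)-α-tocotrienol, via chroman-4,6-diol aluminate 13 (not isolated)
Conditions: LiAlH4 (3 equiv), Et2O, 0 °C; then AlCl3 (4 equiv) in Et2O, 0 °C to reflux; aqueous KNaC4H4O6 work-up
Reagents that add atoms: none
Why: LiAlH4 reduces the ketone and cleaves the acetate, and the chloroalanes formed on adding AlCl3 should ionise the benzylic C4–O bond with help from the ortho ring oxygen O1 and deliver hydride (mixed-hydride hydrogenolysis of a chroman-4-one to a chroman), while C2 is not involved and can no longer epimerise by ring opening once C4 is not a carbonyl.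

**Compound list**
1 | 2,3,5-trimethylbenzene-1,4-diol (trimethylhydroquinone) | Cc1cc(O)c(C)c(C)c1O | starting material
2 | 1-(2,5-dihydroxy-3,4,6-trimethylphenyl)ethan-1-one | CC(=O)c1c(O)c(C)c(C)c(O)c1C | intermediate
3 | 1-(2,5-dihydroxy-3,4,6-trimethylphenyl)butane-1,3-dione | CC(=O)CC(=O)c1c(O)c(C)c(C)c(O)c1C | intermediate (not isolated)
4 | 6-hydroxy-2,5,7,8-tetramethyl-4H-chromen-4-one | Cc1cc(=O)c2c(C)c(O)c(C)c(C)c2o1 | intermediate
5 | 2,5,7,8-tetramethyl-4-oxo-4H-chromen-6-yl acetate | Cc1cc(=O)c2c(C)c(OC(C)=O)c(C)c(C)c2o1 | intermediate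
6 | (2E,6E)-3,7,11-trimethyldodeca-2,6,10-trien-1-ol ((2E,6E)-farnesol) | CC(C)=CCC/C(C)=C/CC/C(C)=C/CO | starting material
7 | (2E,6E)-3,7,11-trimethyldodeca-2,6,10-trienal ((2E,6E)-farnesal) | CC(C)=CCC/C(C)=C/CC/C(C)=C/C=O | intermediate
8 | (3E,7E)-4,8,12-trimethyltrideca-1,3,7,11-tetraene | CC(C)=CCC/C(C)=C/CC/C(C)=C/C=C | intermediate
9 | chlorobis(cyclopentadienyl)[(3E,7E)-4,8,12-trimethyltrideca-3,7,11-trien-1-yl]zirconium (cyclopentadienyl rings drawn σ-bonded) | CC(C)=CCC/C(C)=C/CC/C(C)=C/CC[Zr](Cl)(C1C=CC=C1)C1C=CC=C1 | intermediate (not isolated)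
10 | 6-acetoxy-2,5,7,8-tetramethyl-4-(trimethylsilyloxy)chromenylium trifluoromethanesulfonate | Cc1cc(O[Si](C)(C)C)c2c(C)c(OC(C)=O)c(C)c(C)c2[o+]1.[O-]S(=O)(=O)C(F)(F)F | intermediate (not isolated)
11 | (R)-2,5,7,8-tetramethyl-2-[(3E,7E)-4,8,12-trimethyltrideca-3,7,11-trien-1-yl]-4-(trimethylsilyloxy)-2H-chromen-6-yl acetate | CC(C)=CCC/C(C)=C/CC/C(C)=C/CC[C@]1(C)C=C(O[Si](C)(C)C)c2c(C)c(OC(C)=O)c(C)c(C)c2O1 | intermediate (not isolated)
12 | (R)-2,5,7,8-tetramethyl-4-oxo-2-[(3E,7E)-4,8,12-trimethyltrideca-3,7,11-trien-1-yl]chroman-6-yl acetate | CC(C)=CCC/C(C)=C/CC/C(C)=C/CC[C@]1(C)CC(=O)c2c(C)c(OC(C)=O)c(C)c(C)c2O1 | intermediate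
13 | (2R,4RS)-2,5,7,8-tetramethyl-2-[(3E,7E)-4,8,12-trimethyltrideca-3,7,11-trien-1-yl]chromane-4,6-diol, present as its aluminium alkoxide | CC(C)=CCC/C(C)=C/CC/C(C)=C/CC[C@]1(C)CC(O)c2c(C)c(O)c(C)c(C)c2O1 | intermediate (not isolated)
14 | (R)-2,5,7,8-tetramethyl-2-[(3E,7E)-4,8,12-trimethyltrideca-3,7,11-trien-1-yl]chroman-6-ol ((2R,3'E,7'E)-α-tocotrienol) | CC(C)=CCC/C(C)=C/CC/C(C)=C/CC[C@]1(C)CCc2c(C)c(O)c(C)c(C)c2O1 | target

**Step count and risks**
Total step count: 7. Longest linear sequence: 5 (steps 1, 2, 3, 6, 7).

Steps most likely to fail: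

1. Step 6. The chiral copper complex may discriminate poorly between the two faces of the planar benzopyrylium, the acidic 2-methyl group of the cation may be deprotonated instead of C2 being attacked, or transmetalation from zirconium may be too slow to outrun uncatalysed racemic addition. The fallback uses known chemistry and sets out from compound 2 and commercial (5E,9E)-farnesylacetone (CC(C)=CCC/C(C)=C/CC/C(C)=C/CCC(C)=O). Kabbe condensation (pyrrolidine, toluene, reflux with water separation) should give racemic 4-oxo-α-tocotrienol F1. Acetylation (Ac2O, pyridine, DMAP) should give the racemic acetate F2. Preparative HPLC on a cellulose tris(3,5-dimethylphenylcarbamate) phase should then deliver the (R)-enantiomer, at which point the fallback comes back to the route at compound 12. The (S)-enantiomer could be racemised with pyrrolidine through reversible ring opening and recycled.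

2. Step 7. The C4 benzylic cation may be intercepted by the 3'-alkene of the side chain (cation–olefin cyclisation) before hydride is delivered, or hydrogenolysis may stall at the alcohol. The fallback sets out from compound 12 and avoids a free cation. NaBH4 (EtOH/THF, 0 °C) should give the (2R,4RS)-4-hydroxychroman acetate F3. Syn-elimination with methyl N-(triethylammoniosulfonyl)carbamate (Burgess reagent, benzene, 50 °C, dark) should give the (R)-2H-chromene acetate F4. Diimide (2-nitrobenzenesulfonylhydrazide, Et3N, CH2Cl2, rt), which reduces the cis-disubstituted C3=C4 alkene far faster than the trisubstituted ones, should give (R)-α-tocotrienyl acetate F5. Methanolysis (K2CO3, MeOH, argon) then comes back to the route at compound 14.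

3. Step 2. The air-sensitive hydroquinone polyanion may oxidise, ethyl acetate may self-condense, or acylation may occur on oxygen without productive transfer to carbon. The fallback sets out from compound 2. Acetylation of both hydroxyls (Ac2O, pyridine, DMAP) should give the diacetate F6. Baker–Venkataraman O-to-C acyl migration (LiN(SiMe3)2, THF, −78 to 0 °C) should give the β-diketone monoacetate F7. Cyclodehydration (AcOH, cat. H2SO4, 80 °C) then comes back to the route at compound 5, which makes step 3 unnecessary.

**Further compounds**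
F1 | step 6 | racemic 6-hydroxy-2,5,7,8-tetramethyl-2-[(3E,7E)-4,8,12-trimethyltrideca-3,7,11-trien-1-yl]chroman-4-one | CC(C)=CCC/C(C)=C/CC/C(C)=C/CCC1(C)CC(=O)c2c(C)c(O)c(C)c(C)c2O1
F2 | step 6 | racemic 2,5,7,8-tetramethyl-4-oxo-2-[(3E,7E)-4,8,12-trimethyltrideca-3,7,11-trien-1-yl]chroman-6-yl acetate | CC(C)=CCC/C(C)=C/CC/C(C)=C/CCC1(C)CC(=O)c2c(C)c(OC(C)=O)c(C)c(C)c2O1
F3 | step 7 | (2R,4RS)-4-hydroxy-2,5,7,8-tetramethyl-2-[(3E,7E)-4,8,12-trimethyltrideca-3,7,11-trien-1-yl]chroman-6-yl acetate | CC(C)=CCC/C(C)=C/CC/C(C)=C/CC[C@]1(C)CC(O)c2c(C)c(OC(C)=O)c(C)c(C)c2O1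
F4 | step 7 | (R)-2,5,7,8-tetramethyl-2-[(3E,7E)-4,8,12-trimethyltrideca-3,7,11-trien-1-yl]-2H-chromen-6-yl acetate | CC(C)=CCC/C(C)=C/CC/C(C)=C/CC[C@]1(C)C=Cc2c(C)c(OC(C)=O)c(C)c(C)c2O1
F5 | step 7 | (R)-2,5,7,8-tetramethyl-2-[(3E,7E)-4,8,12-trimethyltrideca-3,7,11-trien-1-yl]chroman-6-yl acetate | CC(C)=CCC/C(C)=C/CC/C(C)=C/CC[C@]1(C)CCc2c(C)c(OC(C)=O)c(C)c(C)c2O1
F6 | step 2 | 2-acetyl-3,5,6-trimethyl-1,4-phenylene diacetate | CC(=O)c1c(OC(C)=O)c(C)c(C)c(OC(C)=O)c1C
F7 | step 2 | 4-hydroxy-2,3,6-trimethyl-5-(3-oxobutanoyl)phenyl acetate | CC(=O)CC(=O)c1c(O)c(C)c(C)c(OC(C)=O)c1C
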